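**Assumption:** Locants follow 3,7-dioxabicyclo[3.3.0]octane numbering of the target (C1 carbinol carbon, C2 and C6 aryl-bearing carbons, O3, C4, C5 ring-fusion CH, O7, C8). Ring A = C1–C5–C6–O7–C8 and ring B = C1–C2–O3–C4–C5. The target is read as the (1S,2S,5R,6R) isomer: both aryl groups endo, with OH, H-2, H-5 and H-6 all on the convex face.

**Retrosynthetic overview**
1. 18 ⇐ hydride delivery on the convex face to the C2 oxocarbenium ion ⇐ addition of the aryllithium to the ring B lactone carbonyl (C2) of bicyclic hydroxy lactone 13.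
2. 13 ⇐ ring A closure: the exocyclic C1=C8 methylene of lactone 11 is oxidised to a spiro-epoxide, which the C6 hydroxyl opens at C8. The enabling feature is that C1=C8 sits on ring B next to C5, which carries the C6 carbinol, so O7 can reach C8 in a five-membered closure and the epoxide oxygen is left as the C1 hydroxyl.
3. 11 ⇐ α-methylenation of hydroxy lactone 8 ⇐ syn hydroboration of E-arylidene lactone 6 (the E geometry becomes the C5/C6 pair that later holds the C6 aryl endo).
4. 6 ⇐ Stobbe condensation of 3,4-dimethoxybenzaldehyde with diethyl succinate. Ring order: ring B (as lactone) first, ring A last.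

Key step: step 5

**Route**

Step 1
Reactants: 1 3,4-dimethoxybenzaldehyde; 2 diethyl succinate
Product: 4 (E)-4-(3,4-dimethoxyphenyl)-3-(ethoxycarbonyl)but-3-enoic acid, via paraconate lactone 3 (not isolated)
Conditions: KOt-Bu, t-BuOH, reflux; then aq HCl
Reagents that add atoms: none
Why: Stobbe condensation (aldol addition, lactonisation to 3, E1cB ring opening) should give the half-ester with the aryl group trans to the ester, and this E geometry is carried into C5/C6 later.

Step 2
Reactants: 4 (E)-4-(3,4-dimethoxyphenyl)-3-(ethoxycarbonyl)but-3-enoic acid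
Product: 6 (E)-4-(3,4-dimethoxybenzylidene)dihydrofuran-2(3H)-one, via hydroxy acid 5 (not isolated)
Conditions: i-Bu2AlH (3.3 equiv), CH2Cl2, −78 °C; then 1 M HCl, 0 °C to rt
Reagents that add atoms: none
Why: Chemoselective 1,2-reduction of the conjugated ester by i-Bu2AlH, with the acid masked as its aluminium carboxylate, should give γ-hydroxy acid 5, which lactonises on acidification to ring B (C2 as lactone carbonyl, C4 as OCH2) with the alkene geometry unchanged.

Step 3
Reactants: 6 (E)-4-(3,4-dimethoxybenzylidene)dihydrofuran-2(3H)-one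
Product: 8 (R)-4-[(R)-(3,4-dimethoxyphenyl)(hydroxy)methyl]dihydrofuran-2(3H)-one, via alkylborane 7 (not isolated)
Conditions: isopinocampheylborane (IpcBH2, from (+)-α-pinene), Et2O, −25 °C; then 30% H2O2, aq NaOAc, 0 °C to rt
Reagents that add atoms: hydrogen peroxide OO
Why: Asymmetric hydroboration–oxidation of a trisubstituted alkene: boron should add to the less substituted benzylic carbon C6 and hydrogen to C5 on the same face, so the E geometry fixes the C5/C6 relative configuration, the reagent fixes the absolute sense (assigned by analogy with trans- and trisubstituted alkenes, to be confirmed; the antipodal reagent is available), and oxidation proceeds with retention.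

Step 4
Reactants: 8 (R)-4-[(R)-(3,4-dimethoxyphenyl)(hydroxy)methyl]dihydrofuran-2(3H)-one
Product: 11 (R)-4-[(R)-(3,4-dimethoxyphenyl)(hydroxy)methyl]-3-methylenedihydrofuran-2(3H)-one, via Mannich base 9 (not isolated), via ammonium iodide 10 (not isolated)
Conditions: LiN(i-Pr)2 (2.3 equiv), THF, −78 °C; CH2=NMe2+ I−, −78 to 0 °C; H2O; then MeI, MeOH, rt; then aq NaHCO3, EtOAc, rt
Reagents that add atoms: N,N-dimethylmethyleneiminium iodide (Eschenmoser's salt) C=[N+](C)C.[I-]
Why: Mannich α-aminomethylation of the alkoxide/enolate dianion (the enolised lactone cannot translactonise), then quaternisation and E1cB loss of trimethylamine, should install C8 as the exocyclic methylene; C5 and C6 are untouched and C1 becomes sp2.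

Step 5
Reactants: 11 (R)-4-[(R)-(3,4-dimethoxyphenyl)(hydroxy)methyl]-3-methylenedihydrofuran-2(3H)-one
Product: 13 (1S,5R,6R)-6-(3,4-dimethoxyphenyl)-1-hydroxy-3,7-dioxabicyclo[3.3.0]octan-2-one, via spiro-epoxide 12 (not isolated)
Conditions: t-BuOOH (1.5 equiv), DBU (0.3 equiv), CH2Cl2, 0 °C; then camphorsulfonic acid (0.5 equiv), 0 °C to rt
Reagents that add atoms: tert-butyl hydroperoxide CC(C)(C)OO
Why: In a Weitz–Scheffer epoxidation, t-BuOO− adds to C8 of the electron-poor exocyclic alkene and the lactone enolate closes on oxygen from the face anti to the C5 substituent, giving spiro-epoxide 12 with its CH2 (C8) syn to the C6 side chain. On acidification the C6 hydroxyl opens the epoxide at the primary C8 by SN2, which forms the O7–C8 bond and ring A in a five-membered closure whose breaking C8–O bond lies outside the new ring (exo-tet), and leaves the epoxide oxygen as the tertiary C1 hydroxyl. The closest known reaction types are the alkaline hydroperoxide epoxidation of α-methylene-γ-butyrolactones and the acid-catalysed cyclisation of hydroxy epoxides to 3-hydroxytetrahydrofurans. The new stereocentre C1 is controlled by the C5 stereocentre through face selection in the oxygen transfer, and only the epoxide with C8 syn to the side chain can cyclise, so the product should be cis-fused with OH on the convex face; C5 and C6 are not touched because the C6–O bond is never broken. The step needs chemoselectivity for the acrylate-type alkene over the electron-rich arenes and the benzylic alcohol (secured by the nucleophilic oxidant), and regioselectivity for attack at CH2 rather than at the quaternary α-carbon (secured by SN2 at the primary centre and by the carbonyl, which disfavours ionisation at C1). Closing under acid rather than through the alkoxide avoids translactonisation of ring B and base-induced migration of the exocyclic alkene.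

Step 6
Reactants: 13 (1S,5R,6R)-6-(3,4-dimethoxyphenyl)-1-hydroxy-3,7-dioxabicyclo[3.3.0]octan-2-one; 14 4-bromo-1,2-dimethoxybenzene
Product: 16 (1S,5R,6R)-2,6-bis(3,4-dimethoxyphenyl)-3,7-dioxabicyclo[3.3.0]octane-1,2-diol (both C2 epimers), via aryllithium 15 (not isolated)
Conditions: 14, n-BuLi, THF, −78 °C (3 equiv of 15); then 13, −78 °C; aq NH4Cl
Reagents that add atoms: none
Why: Bromine–lithium exchange then 1,2-addition of the aryllithium to the lactone carbonyl (the first equivalent deprotonates the C1 hydroxyl) should stop at the lithium hemiketalate, as in additions to sugar lactones, so the second aryl enters at C2 with its configuration still open.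

Step 7
Reactants: 16 (1S,5R,6R)-2,6-bis(3,4-dimethoxyphenyl)-3,7-dioxabicyclo[3.3.0]octane-1,2-diol
Product: 18 (1S,2S,5R,6R)-2,6-bis(3,4-dimethoxyphenyl)-3,7-dioxabicyclo[3.3.0]octan-1-ol, via oxocarbenium ion 17 (not isolated)
Conditions: Et3SiH, BF3·OEt2, CH2Cl2, −78 to −40 °C
Reagents that add atoms: none
Why: Ionic hydrogenation of the hemiketal: BF3 should ionise C2 to the aryl-stabilised oxocarbenium ion 17 and Et3SiH should deliver hydride from the convex face (the concave face is blocked by ring A and the endo C6 aryl), placing H-2 cis to the C1 hydroxyl and the aryl group endo.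

**Compound list**
1 | 3,4-dimethoxybenzaldehyde | COc1ccc(C=O)cc1OC | starting material
2 | diethyl succinate | CCOC(=O)CCC(=O)OCC | starting material
3 | ethyl 2-(3,4-dimethoxyphenyl)-5-oxotetrahydrofuran-3-carboxylate (paraconate lactone, mixture of stereoisomers) | CCOC(=O)C1CC(=O)OC1c1ccc(OC)c(OC)c1 | intermediate
4 | (E)-4-(3,4-dimethoxyphenyl)-3-(ethoxycarbonyl)but-3-enoic acid | COc1ccc(/C=C(\CC(=O)O)C(=O)OCC)cc1OC | intermediate
5 | (E)-4-(3,4-dimethoxyphenyl)-3-(hydroxymethyl)but-3-enoic acid | COc1ccc(/C=C(\CC(=O)O)CO)cc1OC | intermediate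
6 | (E)-4-(3,4-dimethoxybenzylidene)dihydrofuran-2(3H)-one | COc1ccc(/C=C2\CC(=O)OC2)cc1OC | intermediate
7 | [(R)-(3,4-dimethoxyphenyl)((S)-5-oxotetrahydrofuran-3-yl)methyl](isopinocampheyl)borane | C[C@H]1[C@H](B[C@@H](c3ccc(OC)c(OC)c3)[C@H]3COC(=O)C3)C[C@@H]2C[C@H]1C2(C)C | intermediate
8 | (R)-4-[(R)-(3,4-dimethoxyphenyl)(hydroxy)methyl]dihydrofuran-2(3H)-one | COc1ccc([C@H](O)[C@H]2COC(=O)C2)cc1OC | intermediate
9 | (3S,4R)-3-[(dimethylamino)methyl]-4-[(R)-(3,4-dimethoxyphenyl)(hydroxy)methyl]dihydrofuran-2(3H)-one | COc1ccc([C@H](O)[C@H]2COC(=O)[C@@H]2CN(C)C)cc1OC | intermediate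
10 | {(3S,4R)-4-[(R)-(3,4-dimethoxyphenyl)(hydroxy)methyl]-2-oxotetrahydrofuran-3-yl}methyl(trimethyl)ammonium iodide | COc1ccc([C@H](O)[C@H]2COC(=O)[C@@H]2C[N+](C)(C)C)cc1OC.[I-] | intermediate
11 | (R)-4-[(R)-(3,4-dimethoxyphenyl)(hydroxy)methyl]-3-methylenedihydrofuran-2(3H)-one | COc1ccc([C@H](O)[C@H]2COC(=O)C2=C)cc1OC | intermediate
12 | (3S,7R)-7-[(R)-(3,4-dimethoxyphenyl)(hydroxy)methyl]-1,5-dioxaspiro[2.4]heptan-4-one | COc1ccc([C@H](O)[C@H]2COC(=O)[C@@]23CO3)cc1OC | intermediate
13 | (1S,5R,6R)-6-(3,4-dimethoxyphenyl)-1-hydroxy-3,7-dioxabicyclo[3.3.0]octan-2-one | COc1ccc([C@@H]2OC[C@@]3(O)[C@@H]2COC3=O)cc1OC | intermediate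
14 | 4-bromo-1,2-dimethoxybenzene | COc1ccc(Br)cc1OC | starting material
15 | 3,4-dimethoxyphenyllithium | [Li]c1ccc(OC)c(OC)c1 | intermediate
16 | (1S,5R,6R)-2,6-bis(3,4-dimethoxyphenyl)-3,7-dioxabicyclo[3.3.0]octane-1,2-diol (both C2 epimers) | COc1ccc([C@@H]2OC[C@@]3(O)[C@@H]2COC3(O)c2ccc(OC)c(OC)c2)cc1OC | intermediate
17 | (1S,5R,6R)-2,6-bis(3,4-dimethoxyphenyl)-1-hydroxy-7-oxa-3-oxoniabicyclo[3.3.0]oct-2-ene (oxocarbenium ion) | COc1ccc([C@@H]2OC[C@@]3(O)[C@@H]2C[O+]=C3c2ccc(OC)c(OC)c2)cc1OC | intermediate
18 | (1S,2S,5R,6R)-2,6-bis(3,4-dimethoxyphenyl)-3,7-dioxabicyclo[3.3.0]octan-1-ol | COc1ccc([C@@H]2OC[C@@]3(O)[C@@H]2CO[C@H]3c2ccc(OC)c(OC)c2)cc1OC | target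

**Step count and risks**

Total step count: 7. Longest linear sequence: 7 steps (1 and 2 to 18); 14 enters at step 6.

Steps most likely to fail:

Step 5. The oxygen transfer may lose facial control, or base may trigger side reactions of 11 before epoxidation (5-endo conjugate addition of the hydroxyl, translactonisation, migration of the exocyclic alkene into the ring). The fallback sets out from 11. Dihydroxylation with OsO4 (cat.) and N-methylmorpholine N-oxide from the face anti to the C5 substituent should give (3S,4R)-3-hydroxy-3-(hydroxymethyl)-4-[(R)-(3,4-dimethoxyphenyl)(hydroxy)methyl]dihydrofuran-2(3H)-one F1. TsCl in pyridine at 0 °C should sulfonylate only the primary hydroxyl to give the primary tosylate F2. Warming with DBU in CH2Cl2 should close ring A by displacement at the primary carbon, directly or through epoxide 12, and the route is rejoined at 13.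

Step 3. Enantio-induction by the chiral borane may be incomplete, or some boron may add at C5. The fallback sets out from 6. Hydroboration with BH3·SMe2 and the same buffered H2O2 oxidation should give racemic 8, with the same relative configuration because syn addition to the E alkene does not depend on the borane. The racemate, 8 together with its mirror image (S)-4-[(S)-(3,4-dimethoxyphenyl)(hydroxy)methyl]dihydrofuran-2(3H)-one F3, is resolved by preparative chromatography on a chiral stationary phase, and the route is rejoined at 8.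

Step 7. BF3 may ionise the electron-rich benzylic C6–O7 ether, causing drift of the C6 aryl to exo or reductive ring opening, or hydride may not discriminate the faces fully. The fallback sets out from 16. Zn(BH4)2 in Et2O at −20 °C should reduce the ring-opened hydroxy-ketone tautomer under chelation control (zinc bridging the C1 hydroxyl and the ketone, hydride arriving from the C8 side) to (3S,4R,5R)-5-(3,4-dimethoxyphenyl)-3-[(S)-(3,4-dimethoxyphenyl)(hydroxy)methyl]-4-(hydroxymethyl)tetrahydrofuran-3-ol F4. TsCl in pyridine should sulfonylate the primary C4 hydroxyl to give the tosylate F5, which should cyclise by attack of the C2 hydroxyl on C4 with retention at C2. This reaches 18 without a Lewis acid.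

Further compounds
F1 | step 5 | (3S,4R)-3-hydroxy-3-(hydroxymethyl)-4-[(R)-(3,4-dimethoxyphenyl)(hydroxy)methyl]dihydrofuran-2(3H)-one | COc1ccc([C@H](O)[C@H]2COC(=O)[C@@]2(O)CO)cc1OC
F2 | step 5 | {(3S,4R)-3-hydroxy-4-[(R)-(3,4-dimethoxyphenyl)(hydroxy)methyl]-2-oxotetrahydrofuran-3-yl}methyl 4-methylbenzenesulfonate | COc1ccc([C@H](O)[C@H]2COC(=O)[C@@]2(O)COS(=O)(=O)c2ccc(C)cc2)cc1OC
F3 | step 3 | (S)-4-[(S)-(3,4-dimethoxyphenyl)(hydroxy)methyl]dihydrofuran-2(3H)-one | COc1ccc([C@@H](O)[C@@H]2COC(=O)C2)cc1OC
F4 | step 7 | (3S,4R,5R)-5-(3,4-dimethoxyphenyl)-3-[(S)-(3,4-dimethoxyphenyl)(hydroxy)methyl]-4-(hydroxymethyl)tetrahydrofuran-3-ol | COc1ccc([C@@H]2OC[C@@](O)([C@@H]2CO)[C@@H](O)c2ccc(OC)c(OC)c2)cc1OC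
F5 | step 7 | {(2R,3R,4S)-2-(3,4-dimethoxyphenyl)-4-[(S)-(3,4-dimethoxyphenyl)(hydroxy)methyl]-4-hydroxytetrahydrofuran-3-yl}methyl 4-methylbenzenesulfonate | COc1ccc([C@@H]2OC[C@@](O)([C@@H]2COS(=O)(=O)c2ccc(C)cc2)[C@@H](O)c2ccc(OC)c(OC)c2)cc1OC
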